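**Structural features**

The target is a 5,6-dihydro-2H-pyran-2-one (ring atoms O1, C2(=O), C3=C4, C5H2, C6H) whose C6 carries an eight-carbon chain C1'–C8' ending in a phenyl group. Along the chain lie an E alkene C1'=C2', a skipped methylene C3', a free secondary hydroxyl at C4', a methylene C5', an acetoxy group at C6' and an E styryl alkene C7'=C8'. The three stereocentres are C6 (S), C4' (R) and C6' (S). C4' and C6' form an anti-1,3-diol in which only the allylic oxygen is acetylated. C6 and C4' are 1,5-related (anti in the zigzag projection) across the E alkene, so O–C6–C1'=C2'–C3'–C4'–O is an (E)-2-ene-1,5-diol unit. Fragile groups are the conjugated lactone (Michael acceptor, opened by base), the cinnamyl-type acetate (ionisation, and 1,3-shift to the free C4' hydroxyl under base) and any carbonyl intermediate with C5 or C3' in the alpha position (β,γ-unsaturation that slips into conjugation). The real difficulty is twofold: the remote C6/C4' pair has no 1,2- or 1,3-neighbour to lean on, and three secondary oxygens must end as three different functions (lactone, free OH, acetate). The key step exploits the (E)-2-ene-1,5-diol unit O–C6–C1'=C2'–C3'–C4'–O, which is the retron of a double allylboration of two aldehydes by one three-carbon linchpin.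

**Logic of the disconnections**

(Target locants are used for atoms. In the open-chain compounds 19–21 the chain locants C1–C5 correspond to ring atoms C2–C6, and C6–C13 to C1'–C8'.)

23 ⇒ 20. Cut: the ring bond O1–C2, with C2 returned to the alcohol level. Reason: in 20 the primary allylic alcohol at C2 is held by the Z C3=C4 alkene next to the C6 hydroxyl only, so oxidation at C2 closes the ring on C6–O by itself (through 21 and 22) and the C4' hydroxyl stays free without a protecting group. Gain: the ring and its sensitive enoate are replaced by an acyclic triol monoacetate. Demand: oxidation of a primary allylic alcohol beside two secondary ones, with no Z to E isomerisation and no acetate migration.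

20 ⇒ 19. Cut: the O–Si bond on the C2 oxygen. Reason: this oxygen must be masked while C6 is an aldehyde carbon (in 9). Gain: none in skeleton; it only makes the C5 fragment stable. Demand: fluoride conditions that leave the acetate where it is.

19 ⇒ 4 + 9 + 15 (key). Cuts: C6–C1' and C3'–C4'. C1'–C3' become a chiral allyl dianion equivalent (16, made from 4), and C6 and C4' become the carbonyl carbons of 9 and 15. Reason: one operation joins three fragments, sets C6 and C4' as a pair and fixes the E alkene between them. C6'–OAc arrives inside 15, so the product has free hydroxyls only at C6 and C4', exactly the pattern the last disconnection needs. Gain: a C13 chain with three stereocentres falls into an achiral C5 aldehyde, a C3 linchpin and a C5 aldehyde with one stereocentre. Demand: ordered reaction of two different aldehydes, E geometry, 1,5-anti transfer, and survival of a β-acetoxy aldehyde and a β,γ-unsaturated aldehyde.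

15 ⇒ 13 ⇒ 12 ⇒ 10. Cuts: C4'=O back to a terminal alkene (one extra carbon), the O–acetyl bond, then C5'–C6' (allyl to carbonyl). Reason: reagent-controlled allylation of an enal is the most reliable way to set C6'. Gain: the only stereocentre bought outside the key step comes from cinnamaldehyde in one step. Demand: oxidative cleavage of the monosubstituted alkene in the presence of the styryl alkene.

9 ⇒ 8 ⇒ 7 ⇒ 5. Cuts: C6=O back to a primary alcohol, the Z C3=C4 alkene back to an alkyne, then C4–C5 (acetylide plus ethylene oxide, which supplies C5 and C6). Reason: semihydrogenation fixes the Z geometry the lactone needs. Gain: a C3 silyl ether and a C2 epoxide. Demand: the aldehyde must be made and used without moving the double bond.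

4 ⇒ 1. Cuts: the B–C bond and the two B–O bonds. Reason: the unhindered six-membered boronic ester is what lets the second allylboration place its α-substituent equatorial (E alkene). Gain: propargyl bromide, trimethyl borate and a diol. Demand: allenyl, not propargyl, boron connectivity.

**Other disconnections considered**

Alternative 1: Cut C3=C4 of the lactone and build the chain linearly. The forward key step is ring-closing metathesis of acrylate A1 with RuCl2(=CHPh)(PCy3)(H2IMes) (second-generation Grubbs catalyst). A1 would be grown from 10 by three successive asymmetric aldehyde allylations, with oxidative cleavages and one E-olefination in between. This is the plan most chemists would draw first. Each stereocentre is bought separately, the metathesis forms only the easiest bond of the molecule, and the C4' oxygen must be blocked before the C6 oxygen can be acryloylated and unblocked after the acetate is in place. The sequence is therefore long and linear, and the remote C6/C4' relationship is never addressed as a pair.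

Alternative 2: Cut C1'=C2' by cross-metathesis (or a sulfone olefination) between vinyl lactone A2 and homoallylic alcohol A3. The forward step creates no stereocentre, so A2 and A3 each need their own asymmetric chemistry. A2 is a secondary allylic acyloxy olefin, slow in metathesis, while A3 dimerises readily. The E geometry is only a thermodynamic preference, and the catalyst can also engage the styryl and enoate alkenes. The chosen plan makes the same alkene with its geometry fixed by a chair transition state and sets two stereocentres in the same step.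

Alternative 3: Cut C5'–C6' by an aldol reaction of methyl ketone A4 with 10 to give β-hydroxy ketone A5, followed by an Evans–Tishchenko reduction (SmI2 cat., acetaldehyde). That step would set C4' anti and place the acetate on the C6' oxygen in one move, which is an attractive answer to the acetate problem. The weakness is A4: it is a β,γ-unsaturated ketone whose most acidic position is the doubly activated C3' methylene. Enolisation there leads to conjugation and to vinylogous β-elimination of the lactone carboxylate at C6. C6 is also too remote to guide the aldol, so a chiral boron reagent is still needed, and A4 itself requires separate construction of C6 and of the E alkene. The risk sits in the supporting steps and convergence is not improved.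

Key step: step 8

Assumption: the SMILES is read as (6S)-6-[(1E,4R,6S,7E)-6-acetoxy-4-hydroxy-8-phenylocta-1,7-dien-1-yl]-5,6-dihydro-2H-pyran-2-one, and the facial sense of the isopinocampheyl boron reagents is taken from the accepted model for Brown allylboration (reagent from (+)-α-pinene gives the S alcohol from benzaldehyde).

**Route**

Step 1
Reactants: 1 propargyl bromide (3-bromoprop-1-yne)
Product: 4 5,5-dimethyl-2-(propa-1,2-dien-1-yl)-1,3,2-dioxaborinane, via allenylmagnesium bromide 2 (not isolated), via allenylboronic acid 3 (not isolated)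
Conditions: Mg, HgCl2 (cat.), Et2O, 0 °C; B(OMe)3, −78 °C; aq. HCl; then 2,2-dimethylpropane-1,3-diol, MgSO4, Et2O, rt; distillation
Reagents that add atoms: trimethyl borate, COB(OC)OC; 2,2-dimethylpropane-1,3-diol, OCC(C)(C)CO
Why: Grignard formation from propargyl bromide gives the allenyl magnesium species, which borylates with trimethyl borate to the allenylboron isomer; hydrolysis and dehydrative esterification with the diol give the distillable boronic ester.

Step 2
Reactants: 5 tert-butyldimethyl(prop-2-yn-1-yloxy)silane
Product: 7 5-[(tert-butyldimethylsilyl)oxy]pent-3-yn-1-ol, via lithium acetylide 6 (not isolated)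
Conditions: n-BuLi, THF, −78 °C; BF3·OEt2, then ethylene oxide, −78 °C; aq. NaHCO3
Reagents that add atoms: ethylene oxide, C1CO1
Why: Yamaguchi–Hirao alkynylation; the alkynyl trifluoroborate formed in situ opens the BF3-activated epoxide at −78 °C, adding the two carbons that become C5 and C6.

Step 3
Reactants: 7 5-[(tert-butyldimethylsilyl)oxy]pent-3-yn-1-ol
Product: 8 (Z)-5-[(tert-butyldimethylsilyl)oxy]pent-3-en-1-ol
Conditions: H2 (1 atm), Pd/CaCO3–Pb(OAc)2 (Lindlar catalyst), quinoline, EtOAc, rt
Reagents that add atoms: none
Why: Lindlar semihydrogenation adds hydrogen syn on the poisoned palladium surface and stops at the Z alkene that the lactone ring later requires.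

Step 4
Reactants: 8 (Z)-5-[(tert-butyldimethylsilyl)oxy]pent-3-en-1-ol
Product: 9 (Z)-5-[(tert-butyldimethylsilyl)oxy]pent-3-enal
Conditions: Dess–Martin periodinane, NaHCO3, CH2Cl2, 0 °C; short filtration, used at once
Reagents that add atoms: none
Why: Dess–Martin oxidation is non-basic and buffered, the usual way to (Z)-β,γ-unsaturated aldehydes without moving the double bond; the crude aldehyde goes directly into step 8.

Step 5
Reactants: 10 (E)-cinnamaldehyde
Product: 12 (S,E)-1-phenylhexa-1,5-dien-3-ol, via borinate ester 11 (not isolated)
Conditions: (−)-B-allyldiisopinocampheylborane, Et2O, −78 °C; then NaOH, 30% H2O2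
Reagents that add atoms: (−)-B-allyldiisopinocampheylborane (isopinocampheyl groups from (+)-α-pinene), C=CCB([C@@H]1C[C@@H]2C[C@H]([C@H]1C)C2(C)C)[C@@H]1C[C@@H]2C[C@H]([C@H]1C)C2(C)C
Why: Brown allylation through a chair transition state; the isopinocampheyl groups from (+)-α-pinene should direct 1,2-addition to the aldehyde face that gives the S carbinol (the future C6').

Step 6
Reactants: 12 (S,E)-1-phenylhexa-1,5-dien-3-ol
Product: 13 (S,E)-1-phenylhexa-1,5-dien-3-yl acetate
Conditions: Ac2O, pyridine, DMAP (cat.), CH2Cl2, 0 °C to rt
Reagents that add atoms: acetic anhydride, CC(=O)OC(C)=O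
Why: DMAP-catalysed acetylation places the final acetate on the C6' oxygen while it is the only hydroxyl in the molecule, so no later regioselective acetylation is needed.

Step 7
Reactants: 13 (S,E)-1-phenylhexa-1,5-dien-3-yl acetate
Product: 15 (S,E)-3-acetoxy-5-phenylpent-4-enal [(S,E)-5-oxo-1-phenylpent-1-en-3-yl acetate], via terminal diol 14 (not isolated)
Conditions: OsO4 (cat.), NaIO4, 2,6-lutidine, 1,4-dioxane/H2O, 0 °C to rt; stopped when 13 is consumed; rapid chromatography on buffered silica
Reagents that add atoms: OsO4 (oxygen-transfer catalyst), O=[Os](=O)(=O)=O; NaIO4 (terminal source of the oxygen), [Na+].[O-]I(=O)(=O)=O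
Why: Lemieux–Johnson cleavage; the unhindered monosubstituted alkene should be osmylated faster than the 1,2-disubstituted styryl alkene, which is inductively deactivated and shielded by the allylic acetate; the stereocentre is not touched.

Step 8
Reactants: 4 5,5-dimethyl-2-(propa-1,2-dien-1-yl)-1,3,2-dioxaborinane; 9 (Z)-5-[(tert-butyldimethylsilyl)oxy]pent-3-enal; 15 (S,E)-3-acetoxy-5-phenylpent-4-enal
Product: 19 (2Z,5S,6E,9R,11S,12E)-1-[(tert-butyldimethylsilyl)oxy]-5,9-dihydroxy-13-phenyltrideca-2,6,12-trien-11-yl acetate, via γ-boryl allylborane 16 (not isolated), via α-substituted allylboronate 17 (not isolated), via bis-boron ester 18 (not isolated)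
Conditions: (+)-Ipc2BH (from (−)-α-pinene), 4, toluene/Et2O, −25 to 0 °C; 9 (slightly less than 1 equiv), −78 °C; then 15, −78 °C to rt; MeOH, pH 7 phosphate buffer, 30% H2O2, 0 °C
Reagents that add atoms: none
Why: This is a one-pot double allylboration of two different aldehydes by a bifunctional γ-boryl allylborane, the closest known reaction type being the double allylboration route to (E)-2-ene-1,5-anti-diols. (+)-Ipc2BH adds across the terminal C=C of 4, and reversible 1,3-boratropic shifts funnel the adduct to the E isomer 16. At −78 °C only the dialkylallylborane end of 16 reacts, adding to 9 through a closed chair transition state in which the isopinocampheyl groups choose the aldehyde face (C6 becomes S, the Brown sense for the reagent from (−)-α-pinene) and the E geometry keeps the boronate equatorial, which gives the anti β-borinyloxy allylboronate 17. On warming, 17 adds to 15 through a second chair in which its bulky α-substituent sits equatorial, as favoured by the unhindered dioxaborinane ester; this forms the E C1'=C2' alkene and transfers the C–B configuration to C4' (R), giving the 1,5-anti pair. No ring is closed. The order of the two aldehydes is secured by the large rate gap between the borane and the boronate and by sequential addition. The chirality transfer should dominate over the resident C6' centre of 15, whose weak 1,3-induction in a closed transition state normally favours the required 1,3-anti product. Aldehydes 9 and 15 and the acetate meet only neutral, non-basic boron species, and the buffered peroxide work-up only cleaves the B–C and B–O bonds of 18.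

Step 9
Reactants: 19 (2Z,5S,6E,9R,11S,12E)-1-[(tert-butyldimethylsilyl)oxy]-5,9-dihydroxy-13-phenyltrideca-2,6,12-trien-11-yl acetate
Product: 20 (2Z,5S,6E,9R,11S,12E)-1,5,9-trihydroxy-13-phenyltrideca-2,6,12-trien-11-yl acetate
Conditions: HF·pyridine, pyridine, THF, 0 °C
Reagents that add atoms: none
Why: Buffered fluoride desilylation of a primary allylic silyl ether; the medium is weakly acidic, so the acetate should neither hydrolyse nor migrate to the C4' hydroxyl.

Step 10
Reactants: 20 (2Z,5S,6E,9R,11S,12E)-1,5,9-trihydroxy-13-phenyltrideca-2,6,12-trien-11-yl acetate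
Product: 23 (6S)-6-[(1E,4R,6S,7E)-6-acetoxy-4-hydroxy-8-phenylocta-1,7-dien-1-yl]-5,6-dihydro-2H-pyran-2-one, via Z-enal 21 (not isolated), via lactol 22 (not isolated)
Conditions: TEMPO (cat.), PhI(OAc)2, CH2Cl2, rt
Reagents that add atoms: none
Why: TEMPO/PhI(OAc)2 oxidative lactonisation of a (Z)-2-ene-1,5-diol; the oxoammonium oxidises the primary allylic alcohol much faster than the secondary ones, the Z-enal 21 is trapped by the C6 hydroxyl as lactol 22, and 22 is oxidised to the lactone, while the C4' hydroxyl has no aldehyde within reach and stays free.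

**Compound list**

1 | propargyl bromide (3-bromoprop-1-yne) | C#CCBr | starting material
2 | allenylmagnesium bromide | C=C=C[Mg]Br | intermediate
3 | allenylboronic acid (propa-1,2-dien-1-ylboronic acid) | C=C=CB(O)O | intermediate
4 | 5,5-dimethyl-2-(propa-1,2-dien-1-yl)-1,3,2-dioxaborinane | C=C=CB1OCC(C)(C)CO1 | intermediate
5 | tert-butyldimethyl(prop-2-yn-1-yloxy)silane | C#CCO[Si](C)(C)C(C)(C)C | starting material
6 | lithium acetylide of 5 | [Li]C#CCO[Si](C)(C)C(C)(C)C | intermediate
7 | 5-[(tert-butyldimethylsilyl)oxy]pent-3-yn-1-ol | OCCC#CCO[Si](C)(C)C(C)(C)C | intermediate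
8 | (Z)-5-[(tert-butyldimethylsilyl)oxy]pent-3-en-1-ol | OCC/C=C\CO[Si](C)(C)C(C)(C)C | intermediate
9 | (Z)-5-[(tert-butyldimethylsilyl)oxy]pent-3-enal | O=CC/C=C\CO[Si](C)(C)C(C)(C)C | intermediate
10 | (E)-cinnamaldehyde | O=C/C=C/c1ccccc1 | starting material
11 | (S,E)-1-phenylhexa-1,5-dien-3-yl bis(isopinocampheyl)borinate (isopinocampheyl from (+)-α-pinene) | C=CC[C@H](OB([C@@H]1C[C@@H]2C[C@H]([C@H]1C)C2(C)C)[C@@H]1C[C@@H]2C[C@H]([C@H]1C)C2(C)C)/C=C/c1ccccc1 | intermediate
12 | (S,E)-1-phenylhexa-1,5-dien-3-ol | C=CC[C@H](O)/C=C/c1ccccc1 | intermediate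
13 | (S,E)-1-phenylhexa-1,5-dien-3-yl acetate | C=CC[C@H](OC(C)=O)/C=C/c1ccccc1 | intermediate
14 | (1E,3S)-5,6-dihydroxy-1-phenylhex-1-en-3-yl acetate (both C5 epimers) | OCC(O)C[C@H](OC(C)=O)/C=C/c1ccccc1 | intermediate
15 | (S,E)-3-acetoxy-5-phenylpent-4-enal | O=CC[C@H](OC(C)=O)/C=C/c1ccccc1 | intermediate
16 | (E)-[3-(5,5-dimethyl-1,3,2-dioxaborinan-2-yl)prop-2-en-1-yl]bis(isopinocampheyl)borane (isopinocampheyl from (−)-α-pinene) | CC1(C)COB(/C=C/CB([C@H]2C[C@H]3C[C@@H]([C@@H]2C)C3(C)C)[C@H]2C[C@H]3C[C@@H]([C@@H]2C)C3(C)C)OC1 | intermediate
17 | (3R,4S,6Z)-8-[(tert-butyldimethylsilyl)oxy]-3-(5,5-dimethyl-1,3,2-dioxaborinan-2-yl)octa-1,6-dien-4-yl bis(isopinocampheyl)borinate | C=C[C@@H](B1OCC(C)(C)CO1)[C@@H](OB([C@H]1C[C@H]2C[C@@H]([C@@H]1C)C2(C)C)[C@H]1C[C@H]2C[C@@H]([C@@H]1C)C2(C)C)C/C=C\CO[Si](C)(C)C(C)(C)C | intermediate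
18 | bis-boron ester of 19 (C6–O borinate with two isopinocampheyl groups, C4'–O borate of the dioxaborinane) | CC(=O)O[C@H](/C=C/c1ccccc1)C[C@H](OB1OCC(C)(C)CO1)C/C=C/[C@@H](OB([C@H]1C[C@H]2C[C@@H]([C@@H]1C)C2(C)C)[C@H]1C[C@H]2C[C@@H]([C@@H]1C)C2(C)C)C/C=C\CO[Si](C)(C)C(C)(C)C | intermediate
19 | (2Z,5S,6E,9R,11S,12E)-1-[(tert-butyldimethylsilyl)oxy]-5,9-dihydroxy-13-phenyltrideca-2,6,12-trien-11-yl acetate | CC(=O)O[C@H](/C=C/c1ccccc1)C[C@H](O)C/C=C/[C@@H](O)C/C=C\CO[Si](C)(C)C(C)(C)C | intermediate
20 | (2Z,5S,6E,9R,11S,12E)-1,5,9-trihydroxy-13-phenyltrideca-2,6,12-trien-11-yl acetate | CC(=O)O[C@H](/C=C/c1ccccc1)C[C@H](O)C/C=C/[C@@H](O)C/C=C\CO | intermediate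
21 | (2Z,5S,6E,9R,11S,12E)-5,9-dihydroxy-1-oxo-13-phenyltrideca-2,6,12-trien-11-yl acetate | CC(=O)O[C@H](/C=C/c1ccccc1)C[C@H](O)C/C=C/[C@@H](O)C/C=C\C=O | intermediate
22 | (1E,3S,5R,7E)-5-hydroxy-8-[(2S)-6-hydroxy-3,6-dihydro-2H-pyran-2-yl]-1-phenylocta-1,7-dien-3-yl acetate (both anomers) | CC(=O)O[C@H](/C=C/c1ccccc1)C[C@H](O)C/C=C/[C@@H]1CC=CC(O)O1 | intermediate
23 | (6S)-6-[(1E,4R,6S,7E)-6-acetoxy-4-hydroxy-8-phenylocta-1,7-dien-1-yl]-5,6-dihydro-2H-pyran-2-one | CC(=O)O[C@H](/C=C/c1ccccc1)C[C@H](O)C/C=C/[C@@H]1CC=CC(=O)O1 | target

**Step count and risk**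

Total step count: 10. Longest linear sequence: 6 steps (5, 6, 7, 8, 9, 10, or equally 2, 3, 4, 8, 9, 10).

Step 8 (key step). Most likely failure: during the slow second allylboration at ambient temperature, 15 loses acetic acid by β-elimination (driven by conjugation with the styrene) faster than 17 captures it. A second failure is partial reaction of 17 with its α-substituent axial, which erodes the E and 1,5-anti selectivity. Fallback (from 15, back at 19): the two C–C bonds are made in two separate, fast reactions. 15 is treated at −78 °C with the α-(tributylstannyl)allyl-diisopinocampheylborane generated from tributyl(propa-1,2-dien-1-yl)stannane and (+)-Ipc2BH (hydroboration, then 1,3-boratropic shift; the Ipc sense is chosen by the Brown facial model for an R carbinol). This known stannyl-allylboration should give the vinylstannane (1E,4R,6S,7E)-4-hydroxy-8-phenyl-1-(tributylstannyl)octa-1,7-dien-6-yl acetate F1 before elimination can compete. Iododestannylation (I2, CH2Cl2, 0 °C) gives the vinyl iodide (1E,4R,6S,7E)-4-hydroxy-1-iodo-8-phenylocta-1,7-dien-6-yl acetate F2. A Nozaki–Hiyama–Kishi coupling of F2 with 9 (CrCl2, NiCl2 cat., chiral sulfonamide ligand, THF) then forms C6–C1' and returns to 19; any C6 epimer would be removed by chromatography.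

Step 7. Most likely failure: poor chemoselectivity of the osmylation, so that the styryl alkene is also dihydroxylated and cleaved, and loss of acetic acid from 15 on silica. Fallback (from 10, back at 15): the aldehyde is reached at the acyl oxidation level with no alkene cleavage. Aldol addition of the lithium enolate of N-methoxy-N-methylacetamide to 10 gives racemic (E)-3-hydroxy-N-methoxy-N-methyl-5-phenylpent-4-enamide F3. Lipase-catalysed acylation with vinyl acetate (kinetic resolution; by the Kazlauskas rule with styryl as the large group) should convert the R alcohol into (R,E)-5-[methoxy(methyl)amino]-5-oxo-1-phenylpent-1-en-3-yl acetate F4 and leave (S,E)-3-hydroxy-N-methoxy-N-methyl-5-phenylpent-4-enamide F5. Acetylation of F5 (Ac2O, pyridine) gives (S,E)-5-[methoxy(methyl)amino]-5-oxo-1-phenylpent-1-en-3-yl acetate F6; should the enzyme prefer the other enantiomer, the acetate it forms is F6 itself. Cp2Zr(H)Cl in THF reduces the Weinreb amide of F6 to the aldehyde in the presence of the acetate and returns to 15.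

Step 4. Most likely failure: migration of the Z C3=C4 bond into conjugation with the new aldehyde (the C5 hydrogens are both allylic and alpha to C=O), or Z to E isomerisation during oxidation, work-up or concentration. Fallback (from 5 through its acetylide 6, back at 9): the aldehyde is released by glycol cleavage at neutral pH instead of alcohol oxidation. Alkylation of 6 with allyl bromide (CuI cat.) gives tert-butyl(hex-5-en-2-yn-1-yloxy)dimethylsilane F7. OsO4/N-methylmorpholine N-oxide dihydroxylates its only alkene to 6-[(tert-butyldimethylsilyl)oxy]hex-4-yne-1,2-diol F8. Semihydrogenation over Pd/CaCO3–Pb(OAc)2 gives (Z)-6-[(tert-butyldimethylsilyl)oxy]hex-4-ene-1,2-diol F9, a storable precursor. NaIO4 on silica in CH2Cl2 cleaves F9 to 9, which is filtered and transferred directly into the solution of 16 without concentration.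

**Further compounds**

F1 | step 8 | (1E,4R,6S,7E)-4-hydroxy-8-phenyl-1-(tributylstannyl)octa-1,7-dien-6-yl acetate | CC(=O)O[C@H](/C=C/c1ccccc1)C[C@H](O)C/C=C/[Sn](CCCC)(CCCC)CCCC
F2 | step 8 | (1E,4R,6S,7E)-4-hydroxy-1-iodo-8-phenylocta-1,7-dien-6-yl acetate | CC(=O)O[C@H](/C=C/c1ccccc1)C[C@H](O)C/C=C/I
F3 | step 7 | racemic (E)-3-hydroxy-N-methoxy-N-methyl-5-phenylpent-4-enamide | CON(C)C(=O)CC(O)/C=C/c1ccccc1
F4 | step 7 | (R,E)-5-[methoxy(methyl)amino]-5-oxo-1-phenylpent-1-en-3-yl acetate | CON(C)C(=O)C[C@@H](OC(C)=O)/C=C/c1ccccc1
F5 | step 7 | (S,E)-3-hydroxy-N-methoxy-N-methyl-5-phenylpent-4-enamide | CON(C)C(=O)C[C@H](O)/C=C/c1ccccc1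
F6 | step 7 | (S,E)-5-[methoxy(methyl)amino]-5-oxo-1-phenylpent-1-en-3-yl acetate | CON(C)C(=O)C[C@H](OC(C)=O)/C=C/c1ccccc1
F7 | step 4 | tert-butyl(hex-5-en-2-yn-1-yloxy)dimethylsilane | C=CCC#CCO[Si](C)(C)C(C)(C)C
F8 | step 4 | 6-[(tert-butyldimethylsilyl)oxy]hex-4-yne-1,2-diol (racemic) | OCC(O)CC#CCO[Si](C)(C)C(C)(C)C
F9 | step 4 | (Z)-6-[(tert-butyldimethylsilyl)oxy]hex-4-ene-1,2-diol (racemic) | OCC(O)C/C=C\CO[Si](C)(C)C(C)(C)C
A1 | alternative 1 | (4S,5E,8R,10S,11E)-10-acetoxy-8-[(tert-butyldimethylsilyl)oxy]-12-phenyldodeca-1,5,11-trien-4-yl acrylate | CC(=O)O[C@H](/C=C/c1ccccc1)C[C@H](O[Si](C)(C)C(C)(C)C)C/C=C/[C@H](CC=C)OC(=O)C=C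
A2 | alternative 2 | (S)-6-vinyl-5,6-dihydro-2H-pyran-2-one | C=C[C@@H]1CC=CC(=O)O1
A3 | alternative 2 | (4R,6S,7E)-4-hydroxy-8-phenylocta-1,7-dien-6-yl acetate | CC(=O)O[C@H](/C=C/c1ccccc1)C[C@H](O)CC=C
A4 | alternative 3 | (S)-6-[(E)-4-oxopent-1-en-1-yl]-5,6-dihydro-2H-pyran-2-one | CC(=O)C/C=C/[C@@H]1CC=CC(=O)O1
A5 | alternative 3 | (S)-6-[(1E,6S,7E)-6-hydroxy-4-oxo-8-phenylocta-1,7-dien-1-yl]-5,6-dihydro-2H-pyran-2-one | O[C@H](/C=C/c1ccccc1)CC(=O)C/C=C/[C@@H]1CC=CC(=O)O1
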